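**Plan**
- Retrosynthesis (guaiane numbering: C1/C5 ring fusion, C4 carbinol, C6 OAc, C7 iPr, C8 OAng, C10 olefinic C–Me): cut the C8 angelate C–O bond, then C4–OH (back to exocyclic C4=CH2), the C8–H bond with the C6 acetyl (back to a C8 ketone with free C6–OH), the C6–O bond (back to a C6=C7–C8=O enone), and last the two ring bonds C5–C1 and C5–C6.
- Enabling feature: in the seven-membered ring C10(Me) and C7(iPr) stand 1,4 with oxygen on C8 next to C7, which is the thymol pattern. C1=C10 is an arene bond left in place. The one atom an arene cannot supply, the sp3 ring-fusion CH C5, sits next to carbinol carbon C4, so it can be the carbene carbon of an arylethyl diazomethyl ketone.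
- Forward: thymol methyl ether receives the C2–C3–C4–C5 chain para to OMe (iodination, Heck, diazo transfer). The carbene then closes the five-membered ring and expands the benzene ring to the seven-membered ring in one step. Methylenation, enol ether hydrolysis, C6 oxygenation, C8 reduction with acetyl transfer, C4 hydration and angeloylation follow.
- Stereochemistry: C5 from the chiral copper catalyst in the ring expansion; C6 by boryl addition anti to the five-membered ring; C7 by kinetic enolate protonation anti to boron; C8 by intramolecular hydride delivery from the C6 hemiacetal (1,3-anti); C4 by O2 capture of the tertiary radical anti to the C6 branch.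

Key step: step 4

Remark: thymol methyl ether is taken as purchasable (otherwise one O-methylation of thymol); locants C1–C10 in the text are guaiane locants as defined above, while systematic names use azulene numbering.

**Step 1**
Reactants: 1 thymol methyl ether (1-methoxy-4-methyl-2-(propan-2-yl)benzene)
Product: 2 1-iodo-4-methoxy-2-methyl-5-(propan-2-yl)benzene
Conditions: NIS, CF3CO2H (cat.), MeCN, 25 °C
Reagents that add atoms: N-iodosuccinimide, O=C1CCC(=O)N1I
Why: Electrophilic aromatic iodination should go para to OMe, the most activated and least hindered position, which is also ortho to the methyl group as the later ring fusion requires.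

**Step 2**
Reactants: 2 1-iodo-4-methoxy-2-methyl-5-(propan-2-yl)benzene; 3 but-3-en-2-ol (racemic)
Product: 4 4-[4-methoxy-2-methyl-5-(propan-2-yl)phenyl]butan-2-one
Conditions: Pd(OAc)2 (3 mol %), Bu4NCl, NaHCO3, DMF, 60 °C
Reagents that add atoms: none
Why: Heck arylation of an allylic alcohol under ligand-free phase-transfer conditions: the aryl group adds to the terminal carbon and β-hydride elimination toward the carbinol gives the enol, hence the saturated methyl ketone directly.

**Step 3**
Reactants: 4 4-[4-methoxy-2-methyl-5-(propan-2-yl)phenyl]butan-2-one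
Product: 6 1-diazo-4-[4-methoxy-2-methyl-5-(propan-2-yl)phenyl]butan-2-one, via trifluoroacetyl ketone 5 (not isolated)
Conditions: LiN(SiMe3)2, THF, −78 °C; CF3CO2CH2CF3; aq. HCl; then MsN3, Et3N, H2O, MeCN, 25 °C
Reagents that add atoms: methanesulfonyl azide, CS(=O)(=O)N=[N+]=[N-]; 2,2,2-trifluoroethyl trifluoroacetate, O=C(OCC(F)(F)F)C(F)(F)F (its atoms stay only in 5)
Why: Detrifluoroacetylative diazo transfer (Regitz type): kinetic deprotonation at the methyl group, Claisen trifluoroacetylation to 5 and diazo transfer with loss of the trifluoroacetyl group should place the diazo group on the terminal carbon only.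

**Step 4**
Reactants: 6 1-diazo-4-[4-methoxy-2-methyl-5-(propan-2-yl)phenyl]butan-2-one
Product: 8 (8aS)-6-methoxy-4-methyl-7-(propan-2-yl)-3,8a-dihydroazulen-1(2H)-one, via norcaradiene 7 (not isolated)
Conditions: CuCl (5 mol %), NaB[3,5-(CF3)2C6H3]4 (6 mol %), 2,2'-(propane-2,2-diyl)bis[(4R)-4-phenyl-4,5-dihydro-1,3-oxazole] (6 mol %; the ligand antipode is used if the sense of induction requires it), CH2Cl2, 40 °C, slow addition of 6; filtration through basic Al2O3
Reagents that add atoms: none
Why: Intramolecular Buchner reaction: the copper carbene formed from 6 by loss of N2 adds across the ipso/ortho C=C bond of the arene to give norcaradiene 7, whose disrotatory 6π electrocyclic opening cleaves the former aromatic C–C bond, so the six-membered arene becomes the seven-membered ring with the carbene carbon inserted as C5. The closest known reaction type is the conversion of 1-diazo-4-arylbutan-2-ones into 3,8a-dihydroazulen-1(2H)-ones with Rh2(OAc)4 or, enantioselectively, with cationic copper–bis(oxazoline) catalysts. The five-membered ring closes by 5-exo attack of the carbene carbon on the ipso carbon (three-atom tether), the second bond to the ortho carbon completes the cyclopropane, and the seven-membered ring arises by one-carbon ring expansion, not by closure. The single new stereocenter C5 (C8a) is set by the chiral ligand, which selects one enantiotopic face of the arene, and is untouched by the electrocyclic opening. The step needs regioselectivity between the two ipso–ortho bonds, secured by the ortho methyl group that blocks its side so that only the C–H ortho carbon is attacked, and chemoselectivity for cyclopropanation over aromatic substitution or ipso attack para to OMe, secured by a non-nucleophilic, acid-free medium and acid-free isolation.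

**Step 5**
Reactants: 8 (8aS)-6-methoxy-4-methyl-7-(propan-2-yl)-3,8a-dihydroazulen-1(2H)-one
Product: 9 (8aR)-6-methoxy-4-methyl-1-methylidene-7-(propan-2-yl)-1,2,3,8a-tetrahydroazulene
Conditions: Cp2Ti(μ-CH2)(μ-Cl)AlMe2, pyridine, THF/toluene, −40 → 0 °C; aq. NaOH
Reagents that add atoms: Tebbe reagent, C[Al-]1(C)C[Ti]([Cl+]1)(C1C=CC=C1)C1C=CC=C1
Why: Tebbe methylenation through an oxatitanacyclobutane is non-basic, so the acidic C5–H next to the ketone should not be enolised, and removing the ketone also shuts off the acid-induced rearrangement of the azulenone to a 2-tetralone; the new CH2 is the future C4 methyl.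

**Step 6**
Reactants: 9 (8aR)-6-methoxy-4-methyl-1-methylidene-7-(propan-2-yl)-1,2,3,8a-tetrahydroazulene
Product: 10 (8aR)-4-methyl-1-methylidene-7-(propan-2-yl)-2,3,5,8a-tetrahydroazulen-6(1H)-one
Conditions: (CO2H)2·2H2O (cat.), THF/H2O, 0 °C
Reagents that add atoms: water, O
Why: Kinetic hydrolysis of a conjugated dienol ether: protonation at C9, the carbon next to C–OMe, should give the β,γ-unsaturated ketone, so the tetrasubstituted C1=C10 alkene stays where the arene left it and C6=C7(iPr)–C8=O becomes an enone.

**Step 7**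
Reactants: 10 (8aR)-4-methyl-1-methylidene-7-(propan-2-yl)-2,3,5,8a-tetrahydroazulen-6(1H)-one
Product: 12 (7S,8S,8aR)-8-hydroxy-4-methyl-1-methylidene-7-(propan-2-yl)-2,3,5,7,8,8a-hexahydroazulen-6(1H)-one, via β-boryl ketone 11 (not isolated)
Conditions: CuCl (5 mol %), Xantphos (5 mol %), NaOtBu (6 mol %), B2pin2, MeOH (2 equiv), THF, 0 °C; then NaBO3·4H2O, THF/H2O, 0 °C
Reagents that add atoms: bis(pinacolato)diboron, CC1(C)OB(OC1(C)C)B1OC(C)(C)C(C)(C)O1 (boron stays only in 11); sodium perborate, [Na+].OO[B-](O)(O)O
Why: Copper-catalysed conjugate borylation followed by stereoretentive C–B oxidation: boron should add to C6 on the face anti to the five-membered ring at C5 (cis to H-5), and kinetic protonation of the enolate at C7 anti to the bulky Bpin should place isopropyl cis to the C6 oxygen.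

**Step 8**
Reactants: 12 (7S,8S,8aR)-8-hydroxy-4-methyl-1-methylidene-7-(propan-2-yl)-2,3,5,7,8,8a-hexahydroazulen-6(1H)-one
Product: 14 (6S,7R,8S,8aR)-6-hydroxy-4-methyl-1-methylidene-7-(propan-2-yl)-1,2,3,5,6,7,8,8a-octahydroazulen-8-yl acetate, via acetaldehyde hemiacetal 13 (not isolated)
Conditions: SmI2 (0.3 equiv), MeCHO (8 equiv), THF, −10 °C
Reagents that add atoms: acetaldehyde, CC=O
Why: Evans–Tishchenko reduction: the samarium-bound hemiacetal 13 on O–C6 should deliver hydride intramolecularly to the C8 ketone through a chair-like chelate, giving the 1,3-anti diol monoester with the acyl group on the original hydroxyl, which sets C8 and puts the acetate on C6 in one step.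

**Step 9**
Reactants: 14 (6S,7R,8S,8aR)-6-hydroxy-4-methyl-1-methylidene-7-(propan-2-yl)-1,2,3,5,6,7,8,8a-octahydroazulen-8-yl acetate
Product: 16 (1S,6S,7R,8R,8aR)-1,6-dihydroxy-1,4-dimethyl-7-(propan-2-yl)-1,2,3,5,6,7,8,8a-octahydroazulen-8-yl acetate, via tertiary hydroperoxide 15 (not isolated)
Conditions: Mn(dpm)3 (10 mol %), PhSiH3, O2 (1 atm), iPrOH/CH2Cl2, 0 → 25 °C; then PPh3
Reagents that add atoms: dioxygen, O=O
Why: Mukaiyama hydration (metal-hydride hydrogen atom transfer): H should add to the terminal CH2, the tertiary C4 radical should be trapped by O2 on the face anti to the C6 branch at C5 (OH cis to H-5), and PPh3 reduces hydroperoxide 15; the tetrasubstituted C1=C10 alkene is too hindered for hydrogen atom transfer.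

**Step 10**
Reactants: 16 (1S,6S,7R,8R,8aR)-1,6-dihydroxy-1,4-dimethyl-7-(propan-2-yl)-1,2,3,5,6,7,8,8a-octahydroazulen-8-yl acetate
Product: 17 (1S,6S,7R,8R,8aR)-8-acetoxy-1-hydroxy-1,4-dimethyl-7-(propan-2-yl)-1,2,3,5,6,7,8,8a-octahydroazulen-6-yl (2Z)-2-methylbut-2-enoate (CNP0258590.1)
Conditions: angelic acid, 2,4,6-Cl3C6H2COCl, Et3N, toluene, 25 °C; then 16, 80 °C
Reagents that add atoms: angelic acid, C/C=C(/C)C(=O)O
Why: Yamaguchi-type esterification through the preformed angelic 2,4,6-trichlorobenzoic mixed anhydride should acylate the hindered secondary C8 alcohol without Z→E isomerisation to the tiglate, while the tertiary C4 alcohol is too hindered to react.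

**Compound list**
1 | thymol methyl ether (1-methoxy-4-methyl-2-(propan-2-yl)benzene) | COc1cc(C)ccc1C(C)C | starting material
2 | 1-iodo-4-methoxy-2-methyl-5-(propan-2-yl)benzene | COc1cc(C)c(I)cc1C(C)C | intermediate
3 | but-3-en-2-ol (racemic) | C=CC(C)O | starting material
4 | 4-[4-methoxy-2-methyl-5-(propan-2-yl)phenyl]butan-2-one | COc1cc(C)c(CCC(C)=O)cc1C(C)C | intermediate
5 | 1,1,1-trifluoro-6-[4-methoxy-2-methyl-5-(propan-2-yl)phenyl]hexane-2,4-dione | COc1cc(C)c(CCC(=O)CC(=O)C(F)(F)F)cc1C(C)C | intermediate
6 | 1-diazo-4-[4-methoxy-2-methyl-5-(propan-2-yl)phenyl]butan-2-one | COc1cc(C)c(CCC(=O)C=[N+]=[N-])cc1C(C)C | intermediate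
7 | norcaradiene valence isomer of 8 (cis-fused cyclopropane made of the carbene carbon, the ipso carbon and the unsubstituted ortho carbon; same configuration at the carbene carbon as 8) | COC1=C(C(C)C)[C@H]2[C@@H]3C(=O)CC[C@]23C(C)=C1 | intermediate
8 | (8aS)-6-methoxy-4-methyl-7-(propan-2-yl)-3,8a-dihydroazulen-1(2H)-one | COC1=CC(C)=C2CCC(=O)[C@H]2C=C1C(C)C | intermediate
9 | (8aR)-6-methoxy-4-methyl-1-methylidene-7-(propan-2-yl)-1,2,3,8a-tetrahydroazulene | COC1=CC(C)=C2CCC(=C)[C@H]2C=C1C(C)C | intermediate
10 | (8aR)-4-methyl-1-methylidene-7-(propan-2-yl)-2,3,5,8a-tetrahydroazulen-6(1H)-one | O=C1CC(C)=C2CCC(=C)[C@H]2C=C1C(C)C | intermediate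
11 | (7R,8S,8aR)-4-methyl-1-methylidene-7-(propan-2-yl)-8-(4,4,5,5-tetramethyl-1,3,2-dioxaborolan-2-yl)-2,3,5,7,8,8a-hexahydroazulen-6(1H)-one | O=C1CC(C)=C2CCC(=C)[C@H]2[C@H](B3OC(C)(C)C(C)(C)O3)[C@@H]1C(C)C | intermediate
12 | (7S,8S,8aR)-8-hydroxy-4-methyl-1-methylidene-7-(propan-2-yl)-2,3,5,7,8,8a-hexahydroazulen-6(1H)-one | O=C1CC(C)=C2CCC(=C)[C@H]2[C@H](O)[C@@H]1C(C)C | intermediate
13 | 1-hydroxyethyl ether (acetaldehyde hemiacetal) of 12 at the C8 oxygen, samarium-bound in the flask, hemiacetal carbon unassigned | O=C1CC(C)=C2CCC(=C)[C@H]2[C@H](OC(C)O)[C@@H]1C(C)C | intermediate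
14 | (6S,7R,8S,8aR)-6-hydroxy-4-methyl-1-methylidene-7-(propan-2-yl)-1,2,3,5,6,7,8,8a-octahydroazulen-8-yl acetate | O[C@H]1CC(C)=C2CCC(=C)[C@H]2[C@H](OC(C)=O)[C@@H]1C(C)C | intermediate
15 | (1S,6S,7R,8R,8aR)-1-hydroperoxy-6-hydroxy-1,4-dimethyl-7-(propan-2-yl)-1,2,3,5,6,7,8,8a-octahydroazulen-8-yl acetate | O[C@H]1CC(C)=C2CC[C@](C)(OO)[C@H]2[C@H](OC(C)=O)[C@@H]1C(C)C | intermediate
16 | (1S,6S,7R,8R,8aR)-1,6-dihydroxy-1,4-dimethyl-7-(propan-2-yl)-1,2,3,5,6,7,8,8a-octahydroazulen-8-yl acetate | O[C@H]1CC(C)=C2CC[C@](C)(O)[C@H]2[C@H](OC(C)=O)[C@@H]1C(C)C | intermediate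
17 | (1S,6S,7R,8R,8aR)-8-acetoxy-1-hydroxy-1,4-dimethyl-7-(propan-2-yl)-1,2,3,5,6,7,8,8a-octahydroazulen-6-yl (2Z)-2-methylbut-2-enoate | C/C=C(/C)C(=O)O[C@H]1CC(C)=C2CC[C@](C)(O)[C@H]2[C@H](OC(C)=O)[C@@H]1C(C)C | target

**Count**
Total steps: 10. Longest linear sequence: 10 steps (from 1).

**Steps most likely to fail**

Step 4. The carbene may be diverted to aromatic substitution (leading to a 2-tetralone) or to ipso attack favoured by the para methoxy group, and the cationic copper catalyst may discriminate the arene faces poorly on this pentasubstituted ring. Fallback: setting out from 6, the achiral and best-precedented cycloheptatriene-selective catalyst Rh2(OAc)4 (0.5 mol %, CH2Cl2, 40 °C) should give racemic 6-methoxy-4-methyl-7-(propan-2-yl)-3,8a-dihydroazulen-1(2H)-one F1. The absolute configuration is then secured by resolution instead of catalysis: preparative chromatography on a cellulose tris(3,5-dimethylphenylcarbamate) phase separates 8 from its (8aR)-enantiomer F2. The route is rejoined at 8.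

Step 7. Boryl transfer to the α-isopropyl enone may be slow, the alkoxide-containing protic medium may erode the triply allylic C5 centre by γ-deprotonation, and protonation at C7 may be unselective. Fallback: setting out from 10, nucleophilic Weitz–Scheffer-type epoxidation (tBuOOH, DBU, CH2Cl2, 0 °C) should add oxygen to C6=C7 on the face anti to the five-membered ring to give epoxy ketone F3. SmI2 (2.2 equiv, THF/MeOH, −90 °C) then cleaves the C7–O bond reductively, and the samarium enolate is protonated at low temperature in a separate, tunable event. The route is rejoined at 12.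

Step 8. Intramolecular hydride transfer may fail in the ring-constrained chelate, and the trivalent samarium Lewis acid may open the hindered aldol unit by retro-aldol cleavage or scramble C6/C7. Fallback: setting out from 12, Evans–Saksena reduction (Me4NBH(OAc)3, MeCN/AcOH, −30 °C) should give the anti-6,8-diol F4. Mukaiyama hydration as in step 9 gives triol F5. The less hindered secondary C8 alcohol (flanked by CH2) is angeloylated with the mixed anhydride of step 10 at 60 °C to give monoangelate F6. Ac2O, DMAP, pyridine then acetylates the remaining secondary C6 alcohol, leaving the tertiary C4 alcohol free. The route is rejoined at 17.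

**Further compounds**
F1 | step 4 | racemic 6-methoxy-4-methyl-7-(propan-2-yl)-3,8a-dihydroazulen-1(2H)-one | COC1=CC(C)=C2CCC(=O)C2C=C1C(C)C
F2 | step 4 | (8aR)-6-methoxy-4-methyl-7-(propan-2-yl)-3,8a-dihydroazulen-1(2H)-one | COC1=CC(C)=C2CCC(=O)[C@@H]2C=C1C(C)C
F3 | step 7 | 7,8-epoxide of 10 (azulene locants), epoxide oxygen cis to H-8a | O=C1CC(C)=C2CCC(=C)[C@H]2[C@@H]3O[C@]13C(C)C
F4 | step 8 | (6S,7R,8S,8aR)-4-methyl-1-methylidene-7-(propan-2-yl)-1,2,3,5,6,7,8,8a-octahydroazulene-6,8-diol | O[C@H]1CC(C)=C2CCC(=C)[C@H]2[C@H](O)[C@@H]1C(C)C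
F5 | step 8 | (1S,6S,7R,8R,8aR)-1,4-dimethyl-7-(propan-2-yl)-1,2,3,5,6,7,8,8a-octahydroazulene-1,6,8-triol | O[C@H]1CC(C)=C2CC[C@](C)(O)[C@H]2[C@H](O)[C@@H]1C(C)C
F6 | step 8 | (1S,6S,7S,8R,8aR)-1,8-dihydroxy-1,4-dimethyl-7-(propan-2-yl)-1,2,3,5,6,7,8,8a-octahydroazulen-6-yl (2Z)-2-methylbut-2-enoate | C/C=C(/C)C(=O)O[C@H]1CC(C)=C2CC[C@](C)(O)[C@H]2[C@H](O)[C@@H]1C(C)C
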